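**Plan**

- Retrosynthesis: remove the acetate, the silyl ether and the quinone oxidation level; cut the ring bond C4–C5 of the quinone and rejoin C4 to C1, which folds the hydroquinone back into a 4‑alkenyl‑4‑hydroxy‑3‑methoxycyclobutenone; cut the bond from that carbinol carbon to the internal alkene carbon (alkenyllithium + 3‑methoxycyclobutenedione); cut the chain at the two CH2 groups flanking the carbinol, back to (R)‑epichlorohydrin.
- Enabling feature: in the quinone, C1=O lies between C2(OMe) and C6(CH2R), while C4=O lies between the two ring CH carbons C3 and C5. A cyclobutenone with OMe on C3 and with OH plus a 1‑substituted vinyl group on C4 gives exactly this pattern on ring expansion.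
- Forward: the chain is built first (decyl Grignard and acetylide on the two CH2 arms of epichlorohydrin, silylation, Markovnikov C–Br), then joined to the four‑membered ring; the only ring of the target is closed by a thermal 4π‑opening/6π‑closure cascade; oxidation, desilylation and acetylation finish.
- Stereochemistry: the single stereocentre (R, the acetoxy‑bearing carbon) is bought with (R)‑epichlorohydrin and is never a reacting centre; the carbinol centre of the cyclobutenone is uncontrolled and vanishes on aromatisation.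

Key step: step 7

**Step 1**
Reactants: 1 dimethyl squarate (3,4‑dimethoxycyclobut‑3‑ene‑1,2‑dione)
Product: 3 3‑methoxycyclobut‑3‑ene‑1,2‑dione, via 4‑hydroxy‑2,3‑dimethoxycyclobut‑2‑en‑1‑one 2 (not isolated)
Conditions: LiAlH(Ot‑Bu)3 (1.05 equiv), THF, −78 → −20 °C; cold 1 M HCl, CH2Cl2 extraction; unpurified extract + 12 M HCl (cat.), rt
Reagents that add atoms: water, O
Why: Partial hydride reduction (1,2‑addition of the mild, bulky alkoxyaluminium hydride to one squarate carbonyl) gives carbinol 2, which under acid ionises, takes up water at the methoxy‑bearing C2 and expels methanol to unveil the 1,2‑dione, the standard squarate‑to‑alkoxycyclobutenedione conversion.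

**Step 2**
Reactants: 4 (R)‑epichlorohydrin [(2R)‑2‑(chloromethyl)oxirane]; 5 decylmagnesium bromide
Product: 7 (2R)‑2‑undecyloxirane, via (2R)‑1‑chlorotridecan‑2‑ol 6 (not isolated)
Conditions: CuI (10 mol %), THF, −40 → 0 °C; then 5 M aq NaOH, MeOH, rt
Reagents that add atoms: none
Why: Copper‑catalysed Grignard opening of the epoxide at its unsubstituted carbon (SN2), then base‑induced intramolecular Williamson closure of the chlorohydrin, rebuilds a terminal epoxide; the stereocentre is carried over from 4 because both substitutions occur at CH2 carbons.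

**Step 3**
Reactants: 7 (2R)‑2‑undecyloxirane; 8 lithium acetylide–ethylenediamine complex
Product: 9 (4R)‑pentadec‑1‑yn‑4‑ol
Conditions: DMSO, 0 °C → rt; H2O
Reagents that add atoms: none
Why: SN2 epoxide opening by acetylide at the terminal carbon in DMSO, a standard route to homopropargylic alcohols, breaks no bond to the carbinol centre.

**Step 4**
Reactants: 9 (4R)‑pentadec‑1‑yn‑4‑ol
Product: 10 tert‑butyldimethyl{[(4R)‑pentadec‑1‑yn‑4‑yl]oxy}silane
Conditions: TBSCl, imidazole, DMF, rt
Reagents that add atoms: tert‑butyldimethylsilyl chloride, CC(C)(C)[Si](C)(C)Cl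
Why: Imidazole‑promoted silylation of the secondary alcohol gives an ether that should withstand the organolithium, the thermolysis and the silver oxide oxidation ahead and can be removed at the end with acidic fluoride.

**Step 5**
Reactants: 10 tert‑butyldimethyl{[(4R)‑pentadec‑1‑yn‑4‑yl]oxy}silane
Product: 12 {[(4R)‑2‑bromopentadec‑1‑en‑4‑yl]oxy}(tert‑butyl)dimethylsilane, via (Z)‑alkenylborane 11 (not isolated)
Conditions: B‑Br‑9‑BBN (1.3 equiv), CH2Cl2, 0 °C; then AcOH, 0 °C → rt; aq NaHCO3
Reagents that add atoms: B‑bromo‑9‑borabicyclo[3.3.1]nonane, BrB1C2CCCC1CCC2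
Why: Haloboration/protodeboronation: B–Br adds syn across the terminal alkyne with bromine on the internal carbon and boron on the terminal one, and acetic acid cleaves the alkenyl C–B bond to leave the 2‑bromo‑1‑alkene (net Markovnikov HBr addition) without the double‑bond migration that free HBr would cause.

**Step 6**
Reactants: 12 {[(4R)‑2‑bromopentadec‑1‑en‑4‑yl]oxy}(tert‑butyl)dimethylsilane; 3 3‑methoxycyclobut‑3‑ene‑1,2‑dione
Product: 14 4‑[(4R)‑4‑(tert‑butyldimethylsilyloxy)pentadec‑1‑en‑2‑yl]‑4‑hydroxy‑3‑methoxycyclobut‑2‑en‑1‑one (both C4 epimers), via alkenyllithium 13 (not isolated)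
Conditions: t‑BuLi (2.1 equiv), Et2O, −78 °C; cannulate into 3 (1.2 equiv), THF, −78 °C; sat. aq NH4Cl at −78 °C
Reagents that add atoms: none
Why: Bromine–lithium exchange followed by 1,2‑addition of the alkenyllithium to the ketone‑like carbonyl C2 of 3 (C1 is deactivated as a vinylogous ester), the established regiochemistry of organolithium additions to 3‑alkoxycyclobutenediones; the new carbinol centre forms without control and is erased in step 7.

**Step 7**
Reactants: 14 4‑[(4R)‑4‑(tert‑butyldimethylsilyloxy)pentadec‑1‑en‑2‑yl]‑4‑hydroxy‑3‑methoxycyclobut‑2‑en‑1‑one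
Product: 17 2‑[(2R)‑2‑(tert‑butyldimethylsilyloxy)tridecyl]‑6‑methoxybenzene‑1,4‑diol, via dienylketene 15 (not isolated), via cyclohexa‑2,4‑dienone 16 (not isolated)
Conditions: p‑xylene (0.01 M, degassed), 138 °C, Ar
Reagents that add atoms: none
Why: Heating cleaves the C1–C4 bond of the strained ring by thermally allowed conrotatory 4π‑electrocyclic opening to the (Z)‑dienylketene 15, whose ketene carbon and methylidene terminus then join in a disrotatory 6π‑electrocyclisation to dienone 16, and keto–enol tautomerisation aromatises 16 to hydroquinone 17. The closest known reaction type is the thermal ring expansion of 4‑alkenyl‑4‑hydroxycyclobutenones to hydroquinones (Moore rearrangement). The one ring of the target, the six‑membered carbocycle, closes by 6π‑electrocyclisation, forming the C–C bond between the former C1 of 14 and the alkene CH2, driven by strain release and aromatisation. No stereocentre is created: the carbinol carbon of 14 becomes sp2, so both epimers converge, and the silyloxy‑bearing centre, insulated from the reacting π‑system by a CH2 group, is untouched. The step needs torquoselectivity, and the C4 hydroxyl as the stronger donor rotates outward, so the alkenyl group turns inward, cis to the ketene, as closure requires. The substitution pattern (methoxy and side chain flanking the same oxygenated carbon) is already fixed by the site of carbonyl addition in step 6, and high dilution in a non‑nucleophilic solvent keeps the ketene from being intercepted.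

**Step 8**
Reactants: 17 2‑[(2R)‑2‑(tert‑butyldimethylsilyloxy)tridecyl]‑6‑methoxybenzene‑1,4‑diol
Product: 18 2‑[(2R)‑2‑(tert‑butyldimethylsilyloxy)tridecyl]‑6‑methoxycyclohexa‑2,5‑diene‑1,4‑dione
Conditions: Ag2O, Na2SO4, Et2O, rt, dark
Reagents that add atoms: none
Why: Oxidation of a para‑hydroquinone to the 1,4‑benzoquinone with silver(I) oxide under neutral anhydrous conditions, which should not touch the silyl ether or the stereocentre.

**Step 9**
Reactants: 18 2‑[(2R)‑2‑(tert‑butyldimethylsilyloxy)tridecyl]‑6‑methoxycyclohexa‑2,5‑diene‑1,4‑dione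
Product: 19 2‑[(2R)‑2‑hydroxytridecyl]‑6‑methoxycyclohexa‑2,5‑diene‑1,4‑dione
Conditions: 48% aq HF–MeCN (1:19 v/v), 0 °C → rt
Reagents that add atoms: none
Why: Acidic fluoride desilylation (Si–F bond formation) of the secondary silyl ether under conditions in which the methoxyquinone is stable, whereas basic fluoride sources would attack it.

**Step 10**
Reactants: 19 2‑[(2R)‑2‑hydroxytridecyl]‑6‑methoxycyclohexa‑2,5‑diene‑1,4‑dione
Product: 20 (2R)‑1‑(5‑methoxy‑3,6‑dioxocyclohexa‑1,4‑dien‑1‑yl)tridecan‑2‑yl acetate (CNP0137521.1)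
Conditions: Ac2O, pyridine, CH2Cl2, 0 °C → rt
Reagents that add atoms: acetic anhydride, CC(=O)OC(C)=O
Why: Pyridine‑mediated O‑acylation of the secondary alcohol with acetic anhydride leaves the C–O bond, and hence the R configuration, intact.

**Compound list**

1 | dimethyl squarate (3,4‑dimethoxycyclobut‑3‑ene‑1,2‑dione) | COC1=C(OC)C(=O)C1=O | starting material
2 | 4‑hydroxy‑2,3‑dimethoxycyclobut‑2‑en‑1‑one (racemic) | COC1=C(OC)C(O)C1=O | intermediate
3 | 3‑methoxycyclobut‑3‑ene‑1,2‑dione | COC1=CC(=O)C1=O | intermediate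
4 | (R)‑epichlorohydrin, (2R)‑2‑(chloromethyl)oxirane | ClC[C@H]1CO1 | starting material
5 | decylmagnesium bromide | CCCCCCCCCC[Mg]Br | starting material
6 | (2R)‑1‑chlorotridecan‑2‑ol | ClC[C@H](O)CCCCCCCCCCC | intermediate
7 | (2R)‑2‑undecyloxirane | CCCCCCCCCCC[C@@H]1CO1 | intermediate
8 | lithium acetylide–ethylenediamine complex | [Li]C#C.NCCN | starting material
9 | (4R)‑pentadec‑1‑yn‑4‑ol | CCCCCCCCCCC[C@H](CC#C)O | intermediate
10 | tert‑butyldimethyl{[(4R)‑pentadec‑1‑yn‑4‑yl]oxy}silane | CCCCCCCCCCC[C@H](CC#C)O[Si](C)(C)C(C)(C)C | intermediate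
11 | 9‑[(1Z,4R)‑2‑bromo‑4‑(tert‑butyldimethylsilyloxy)pentadec‑1‑en‑1‑yl]‑9‑borabicyclo[3.3.1]nonane | Br/C(C[C@H](O[Si](C)(C)C(C)(C)C)CCCCCCCCCCC)=C\B1C2CCCC1CCC2 | intermediate
12 | {[(4R)‑2‑bromopentadec‑1‑en‑4‑yl]oxy}(tert‑butyl)dimethylsilane | CCCCCCCCCCC[C@H](CC(Br)=C)O[Si](C)(C)C(C)(C)C | intermediate
13 | [(4R)‑4‑(tert‑butyldimethylsilyloxy)pentadec‑1‑en‑2‑yl]lithium | CCCCCCCCCCC[C@H](CC([Li])=C)O[Si](C)(C)C(C)(C)C | intermediate
14 | 4‑[(4R)‑4‑(tert‑butyldimethylsilyloxy)pentadec‑1‑en‑2‑yl]‑4‑hydroxy‑3‑methoxycyclobut‑2‑en‑1‑one (ring C4 epimers) | CCCCCCCCCCC[C@H](CC(=C)C1(O)C(OC)=CC1=O)O[Si](C)(C)C(C)(C)C | intermediate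
15 | (3Z,7R)‑7‑(tert‑butyldimethylsilyloxy)‑4‑hydroxy‑3‑methoxy‑5‑methylideneoctadeca‑1,3‑dien‑1‑one (dienylketene) | O=C=C/C(OC)=C(/O)C(=C)C[C@H](O[Si](C)(C)C(C)(C)C)CCCCCCCCCCC | intermediate
16 | 5‑[(2R)‑2‑(tert‑butyldimethylsilyloxy)tridecyl]‑4‑hydroxy‑3‑methoxycyclohexa‑2,4‑dien‑1‑one | O=C1C=C(OC)C(O)=C(C[C@H](O[Si](C)(C)C(C)(C)C)CCCCCCCCCCC)C1 | intermediate
17 | 2‑[(2R)‑2‑(tert‑butyldimethylsilyloxy)tridecyl]‑6‑methoxybenzene‑1,4‑diol | CCCCCCCCCCC[C@H](Cc1cc(O)cc(OC)c1O)O[Si](C)(C)C(C)(C)C | intermediate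
18 | 2‑[(2R)‑2‑(tert‑butyldimethylsilyloxy)tridecyl]‑6‑methoxycyclohexa‑2,5‑diene‑1,4‑dione | CCCCCCCCCCC[C@H](CC1=CC(=O)C=C(OC)C1=O)O[Si](C)(C)C(C)(C)C | intermediate
19 | 2‑[(2R)‑2‑hydroxytridecyl]‑6‑methoxycyclohexa‑2,5‑diene‑1,4‑dione | CCCCCCCCCCC[C@H](CC1=CC(=O)C=C(OC)C1=O)O | intermediate
20 | (2R)‑1‑(5‑methoxy‑3,6‑dioxocyclohexa‑1,4‑dien‑1‑yl)tridecan‑2‑yl acetate | CCCCCCCCCCC[C@H](CC1=CC(=O)C=C(OC)C1=O)OC(C)=O | target

**Count**

Total steps: 10. Longest linear sequence: 9 steps (steps 2–10, from 4 to 20); step 1 is a one‑step branch that joins at step 6.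

**Steps most likely to fail**

Step 7. What may go wrong: the dienylketene is intercepted before it cyclises, either by its own enol hydroxyl if some of the material opens with the hydroxyl turned inward (closure to a butenolide), or by dimerisation and adventitious nucleophiles, so that the six‑membered ring does not form cleanly. Fallback: leave the ring expansion and attach the chain to a preformed arene. Setting out from epoxide 7, commercial 1‑methoxy‑2‑(methoxymethoxy)benzene is lithiated ortho to the acetal oxygen (n‑BuLi, THF, 0 °C). The aryllithium opens 7 at its CH2 carbon in the presence of BF3·OEt2 at −78 °C to give (2R)‑1‑[3‑methoxy‑2‑(methoxymethoxy)phenyl]tridecan‑2‑ol F1. Acidic methanolysis of the acetal (HCl, MeOH) gives 2‑[(2R)‑2‑hydroxytridecyl]‑6‑methoxyphenol F2. Fremy's salt (Teuber oxidation, phosphate buffer, acetone–water) then oxidises the free para position, which gives quinone 19; the route is rejoined there for step 10.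

Step 6. What may go wrong: the alkenyllithium attacks the methoxy‑bearing ring carbon of the small, very electrophilic dione 3 (addition–elimination with loss of methoxide) or adds twice, and 3 degrades under the basic conditions, so that little 1,2‑adduct is obtained. Fallback: carry a bulkier alkoxy group through the ring expansion and install the methoxy group last. Commercial diisopropyl squarate is reduced and treated with acid as in step 1 to give, by way of 4‑hydroxy‑2,3‑di(propan‑2‑yloxy)cyclobut‑2‑en‑1‑one F3, the more hindered and more robust 3‑(propan‑2‑yloxy)cyclobut‑3‑ene‑1,2‑dione F4. The fallback sets out from alkenyllithium 13 (made from 12 as in step 6), which is added to F4 to give 4‑[(4R)‑4‑(tert‑butyldimethylsilyloxy)pentadec‑1‑en‑2‑yl]‑4‑hydroxy‑3‑(propan‑2‑yloxy)cyclobut‑2‑en‑1‑one F5. Thermolysis under the conditions of step 7 should give 2‑[(2R)‑2‑(tert‑butyldimethylsilyloxy)tridecyl]‑6‑(propan‑2‑yloxy)benzene‑1,4‑diol F6, and silver(I) oxide should give 2‑[(2R)‑2‑(tert‑butyldimethylsilyloxy)tridecyl]‑6‑(propan‑2‑yloxy)cyclohexa‑2,5‑diene‑1,4‑dione F7. Methanol containing catalytic HCl should then exchange the vinylogous‑ester alkoxy group for methoxy by addition–elimination and cleave the silyl ether in the same operation, which returns the sequence to 19.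

Step 1. What may go wrong: during the acid‑promoted loss of methanol (and on silica) the remaining vinylogous methyl ester is hydrolysed as well, so that the product is lost to the aqueous phase as the free acid. Fallback: make the acid on purpose and esterify it separately. Setting out from 1, reduction as in step 1 to 2 is followed by complete hydrolysis in warm aqueous HCl to 3‑hydroxycyclobut‑3‑ene‑1,2‑dione (semisquaric acid) F8, which is isolated by evaporation and crystallisation. O‑methylation with (trimethylsilyl)diazomethane in MeOH–CH2Cl2 at 0 °C, directly before use, then gives 3, where the route is rejoined.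

**Further compounds**

F1 | step 7 | (2R)‑1‑[3‑methoxy‑2‑(methoxymethoxy)phenyl]tridecan‑2‑ol | CCCCCCCCCCC[C@H](Cc1cccc(OC)c1OCOC)O
F2 | step 7 | 2‑[(2R)‑2‑hydroxytridecyl]‑6‑methoxyphenol | CCCCCCCCCCC[C@H](Cc1cccc(OC)c1O)O
F3 | step 6 | 4‑hydroxy‑2,3‑di(propan‑2‑yloxy)cyclobut‑2‑en‑1‑one (racemic) | CC(C)OC1=C(OC(C)C)C(O)C1=O
F4 | step 6 | 3‑(propan‑2‑yloxy)cyclobut‑3‑ene‑1,2‑dione | CC(C)OC1=CC(=O)C1=O
F5 | step 6 | 4‑[(4R)‑4‑(tert‑butyldimethylsilyloxy)pentadec‑1‑en‑2‑yl]‑4‑hydroxy‑3‑(propan‑2‑yloxy)cyclobut‑2‑en‑1‑one (ring C4 epimers) | CCCCCCCCCCC[C@H](CC(=C)C1(O)C(OC(C)C)=CC1=O)O[Si](C)(C)C(C)(C)C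
F6 | step 6 | 2‑[(2R)‑2‑(tert‑butyldimethylsilyloxy)tridecyl]‑6‑(propan‑2‑yloxy)benzene‑1,4‑diol | CCCCCCCCCCC[C@H](Cc1cc(O)cc(OC(C)C)c1O)O[Si](C)(C)C(C)(C)C
F7 | step 6 | 2‑[(2R)‑2‑(tert‑butyldimethylsilyloxy)tridecyl]‑6‑(propan‑2‑yloxy)cyclohexa‑2,5‑diene‑1,4‑dione | CCCCCCCCCCC[C@H](CC1=CC(=O)C=C(OC(C)C)C1=O)O[Si](C)(C)C(C)(C)C
F8 | step 1 | 3‑hydroxycyclobut‑3‑ene‑1,2‑dione (semisquaric acid) | OC1=CC(=O)C1=O
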